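**Retrosynthetic overview**
- The oxirane is traced back to an isomeric, achiral (mirror-symmetric) oxetane, 3-aryl-oxetan-3-yl isobutyrate. In the forward direction, catalyst-controlled bromide opening of one of its two enantiotopic ring CH2 groups, then a tertiary-to-primary acyl shift and bromohydrin closure, contracts the ring and sets the only stereocentre.
- The oxetane diester is disconnected at the aryl–C bond and at both ester C–O bonds: C,O-dilithiated 2-bromo-4-methoxy-5-methylphenol, oxetan-3-one and two isobutyryl chlorides, joined in one flask.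
- The bromophenol comes from ortho-bromination of 4-methoxy-3-methylphenol.
- Ring order: arene (bought), oxetane (bought as oxetan-3-one, attached in step 2), oxirane (formed last from the oxetane).

Assumption: the squaramide Q = 3-{[3,5-bis(trifluoromethyl)phenyl]amino}-4-{[3,3-dimethyl-1-oxo-1-[2-(phenanthren-9-yl)pyrrolidin-1-yl]butan-2-yl]amino}cyclobut-3-ene-1,2-dione (the unlike diastereomer) is taken as whichever enantiomer sends bromide to the pro-R CH2 of 8; the sense is checked in the first run.

**Step 1**
Reactants: 1 4-methoxy-3-methylphenol; 2 N-bromosuccinimide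
Product: 3 2-bromo-4-methoxy-5-methylphenol
Conditions: NBS (1.0 equiv), i-Pr2NH (10 mol %), CH2Cl2, 0 °C
Reagents that add atoms: N-bromosuccinimide (O=C1CCC(=O)N1Br)
Why: Amine-catalysed electrophilic ortho-bromination of a phenol: OH is the dominant director and, of its two ortho positions, only the one para to CH3 is unhindered (the other is flanked by OH and CH3), while one equivalent of NBS at 0 °C limits over-bromination and oxidation to the quinone; no stereocentre.

**Step 2**
Reactants: 3 2-bromo-4-methoxy-5-methylphenol; 4 oxetan-3-one; 5 2-methylpropanoyl chloride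
Product: 8 3-[5-methoxy-4-methyl-2-(2-methylpropanoyloxy)phenyl]oxetan-3-yl 2-methylpropanoate, via C,O-dilithio phenoxide 6 (not isolated), via dilithium diolate 7 (not isolated)
Conditions: n-BuLi (2.15 equiv), THF, −78 → 0 °C; 4 (1.2 equiv), −78 → 0 °C; then 5 (2.6 equiv), 4-(dimethylamino)pyridine (10 mol %), 0 °C → rt
Reagents that add atoms: oxetan-3-one (O=C1COC1); 2-methylpropanoyl chloride (CC(C)C(Cl)=O)
Why: Bromine–lithium exchange on the lithium phenoxide gives 6, whose aryl carbanion adds 1,2 to the strained, highly electrophilic ketone of 4, and both lithium oxides of 7 (the phenoxide and the tied-back, unhindered tertiary alkoxide) are O-acylated in the same flask; 8 keeps a mirror plane and has no stereocentre.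

**Step 3**
Reactants: 8 3-[5-methoxy-4-methyl-2-(2-methylpropanoyloxy)phenyl]oxetan-3-yl 2-methylpropanoate
Product: 11 [(2S)-2-[5-methoxy-4-methyl-2-(2-methylpropanoyloxy)phenyl]oxiran-2-yl]methyl 2-methylpropanoate, via (R)-bromo silyl ether 9 (not isolated), via (R)-bromo tertiary alkoxide 10 (not isolated)
Conditions: Me3SiBr (1.2 equiv), squaramide Q (5 mol %, enantiomer as required for (R)-9), t-BuOMe, −80 °C; then Bu4N[Ph3SiF2] (TBAT, 1.5 equiv), THF, −80 → 0 °C
Reagents that add atoms: none
Why: Proposed new method: the squaramide binds the bromide of the O-silyl oxetanium bromide ion pair and delivers it by SN2 to the pro-R CH2 of the mirror-symmetric oxetane, which fixes the stereocentre as (R) in 9 without touching any bond at that carbon; fluoride then frees the primary alkoxide, a 1,2 O-to-O acyl shift through a five-membered orthoester-type intermediate moves the tertiary isobutyrate to the primary oxygen, and the tertiary alkoxide 10 closes 3-exo-tet onto CH2Br, so the configuration is retained and only the descriptor changes to (S); the closest known reaction types are hydrogen-bond-donor-catalysed enantioselective Me3SiBr opening of 3,3-disubstituted oxetanes, base-triggered acyl migration in monoacyl 1,2-diols and epoxide closure of bromohydrins, while the 3-acyloxy-3-aryl substrate and the one-flask shift and ring contraction are untested.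

**Compound list**
1 | 4-methoxy-3-methylphenol | COc1ccc(O)cc1C | starting material
2 | N-bromosuccinimide | O=C1CCC(=O)N1Br | starting material
3 | 2-bromo-4-methoxy-5-methylphenol | COc1cc(Br)c(O)cc1C | intermediate
4 | oxetan-3-one | O=C1COC1 | starting material
5 | 2-methylpropanoyl chloride (isobutyryl chloride) | CC(C)C(Cl)=O | starting material
6 | lithium 2-lithio-4-methoxy-5-methylphenoxide | COc1cc([Li])c(O[Li])cc1C | intermediate
7 | dilithium 3-(5-methoxy-4-methyl-2-oxidophenyl)oxetan-3-olate | COc1cc(C2(O[Li])COC2)c(O[Li])cc1C | intermediate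
8 | 3-[5-methoxy-4-methyl-2-(2-methylpropanoyloxy)phenyl]oxetan-3-yl 2-methylpropanoate (achiral) | COc1cc(C2(OC(=O)C(C)C)COC2)c(OC(=O)C(C)C)cc1C | intermediate
9 | [(2R)-1-bromo-2-[5-methoxy-4-methyl-2-(2-methylpropanoyloxy)phenyl]-3-(trimethylsilyloxy)propan-2-yl] 2-methylpropanoate | COc1cc([C@@](OC(=O)C(C)C)(CO[Si](C)(C)C)CBr)c(OC(=O)C(C)C)cc1C | intermediate
10 | tetrabutylammonium (2R)-1-bromo-2-[5-methoxy-4-methyl-2-(2-methylpropanoyloxy)phenyl]-3-(2-methylpropanoyloxy)propan-2-olate | COc1cc([C@@]([O-])(COC(=O)C(C)C)CBr)c(OC(=O)C(C)C)cc1C.CCCC[N+](CCCC)(CCCC)CCCC | intermediate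
11 | [(2S)-2-[5-methoxy-4-methyl-2-(2-methylpropanoyloxy)phenyl]oxiran-2-yl]methyl 2-methylpropanoate | COc1cc([C@@]2(COC(=O)C(C)C)CO2)c(OC(=O)C(C)C)cc1C | target

**Total step count:** 3. **Longest linear sequence:** 3 steps (1 → 3 → 8 → 11).

**Steps most likely to fail and fallbacks**

Step 3 is the main risk. The tertiary ester C=O could take part in the opening (a dioxolanylium path would erode the ee), although the roughly 120° dihedral to the breaking C–O bond in the oxetane disfavours this. The level and sense of induction with an ortho-substituted aryl are unknown. In the cascade, the primary alkoxide could close back to achiral 8 (recyclable, no loss of ee) or acyl transfer from the aryl ester could lead to a dihydrobenzofuran. The fallback breaks symmetry by acylation of a 2-aryl-glycerol instead of by ring opening; it sets out from 3 and comes back at 11. The dilithio species 6 made from 3 is added to 2,2-dimethyl-1,3-dioxan-5-one (THF, −78 °C) to give 5-(2-hydroxy-5-methoxy-4-methylphenyl)-2,2-dimethyl-1,3-dioxan-5-ol F1. Phenol-selective acylation (i-PrCOCl 1.0 equiv, Et3N, CH2Cl2, 0 °C) gives 2-(5-hydroxy-2,2-dimethyl-1,3-dioxan-5-yl)-4-methoxy-5-methylphenyl 2-methylpropanoate F2. Aqueous AcOH/THF removes the acetonide to give the mirror-symmetric triol 4-methoxy-5-methyl-2-(1,2,3-trihydroxypropan-2-yl)phenyl 2-methylpropanoate F3. Desymmetrising mono-isobutyrylation of one enantiotopic CH2OH (CuCl2 with 2,6-bis[(4R)-4-phenyl-4,5-dihydro-1,3-oxazol-2-yl]pyridine or its enantiomer, i-PrCOCl, Et3N, THF, −40 °C; a lipase with vinyl 2-methylpropanoate is the alternative) gives [(2S)-2,3-dihydroxy-2-[5-methoxy-4-methyl-2-(2-methylpropanoyloxy)phenyl]propyl] 2-methylpropanoate F4. Mitsunobu cyclodehydration (PPh3, DIAD, THF, 0 °C) closes the tertiary OH onto the activated primary carbon, with no bond broken at the stereocentre, and gives 11.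

Step 2 can fail through sluggish exchange or low nucleophilicity of the dianion, or through incomplete acylation of the tertiary alkoxide. The fallback uses a protected mono-anion and separate acylation; it sets out from 3 and comes back at 8. Benzylation (BnBr, K2CO3, acetone, reflux) gives 1-(benzyloxy)-2-bromo-4-methoxy-5-methylbenzene F5. Exchange with n-BuLi (1.05 equiv, THF, −78 °C) and addition to 4 gives 3-[2-(benzyloxy)-5-methoxy-4-methylphenyl]oxetan-3-ol F6. Neutral hydrogenolysis (H2, Pd/C, EtOAc) gives 3-(2-hydroxy-5-methoxy-4-methylphenyl)oxetan-3-ol F7. Double acylation (2-methylpropanoic anhydride, Et3N, 4-(dimethylamino)pyridine, CH2Cl2) gives 8.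

Step 1 can fail through over-bromination, oxidation of the electron-rich phenol to the quinone, or a minor regioisomer. The fallback places bromine by directed ortho-metalation; it sets out from 1 and comes back at 3. MOMCl and i-Pr2NEt in CH2Cl2 give 1-methoxy-4-(methoxymethoxy)-2-methylbenzene F8. Lithiation ortho to the OMOM group at its unhindered side (n-BuLi, TMEDA, THF, 0 °C) and quench with 1,2-dibromo-1,1,2,2-tetrachloroethane give 1-bromo-5-methoxy-2-(methoxymethoxy)-4-methylbenzene F9. HCl in MeOH removes the MOM group and gives 3.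

**Further compounds**
F1 | step 3 | 5-(2-hydroxy-5-methoxy-4-methylphenyl)-2,2-dimethyl-1,3-dioxan-5-ol | COc1cc(C2(O)COC(C)(C)OC2)c(O)cc1C
F2 | step 3 | 2-(5-hydroxy-2,2-dimethyl-1,3-dioxan-5-yl)-4-methoxy-5-methylphenyl 2-methylpropanoate | COc1cc(C2(O)COC(C)(C)OC2)c(OC(=O)C(C)C)cc1C
F3 | step 3 | 4-methoxy-5-methyl-2-(1,2,3-trihydroxypropan-2-yl)phenyl 2-methylpropanoate | COc1cc(C(O)(CO)CO)c(OC(=O)C(C)C)cc1C
F4 | step 3 | [(2S)-2,3-dihydroxy-2-[5-methoxy-4-methyl-2-(2-methylpropanoyloxy)phenyl]propyl] 2-methylpropanoate | COc1cc([C@@](O)(COC(=O)C(C)C)CO)c(OC(=O)C(C)C)cc1C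
F5 | step 2 | 1-(benzyloxy)-2-bromo-4-methoxy-5-methylbenzene | COc1cc(Br)c(OCc2ccccc2)cc1C
F6 | step 2 | 3-[2-(benzyloxy)-5-methoxy-4-methylphenyl]oxetan-3-ol | COc1cc(C2(O)COC2)c(OCc2ccccc2)cc1C
F7 | step 2 | 3-(2-hydroxy-5-methoxy-4-methylphenyl)oxetan-3-ol | COc1cc(C2(O)COC2)c(O)cc1C
F8 | step 1 | 1-methoxy-4-(methoxymethoxy)-2-methylbenzene | COCOc1ccc(OC)c(C)c1
F9 | step 1 | 1-bromo-5-methoxy-2-(methoxymethoxy)-4-methylbenzene | COCOc1cc(C)c(OC)cc1Br
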